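Everything rests on cutting ring A at the C4a–C8a bond. Ring A carries two adjacent cis stereocentres, C4a and C8a (C8a holding C1), right beside the C5=C6(Me) alkene. This pattern is what a [3,3] shift inside a six-membered lactone leaves behind. One Ireland–Claisen ring contraction therefore delivers ring A, the C4a–C8a bond, both ring-fusion centres and the trisubstituted alkene, all from one tertiary carbinol centre taken from (R)-linalool. Its precursor is an (R)-6-methyl-δ-valerolactone whose carbinol carbon bears a (1E,4E)-4-methylhexa-1,4-dienyl chain ending in a silyl ether. Ring B is then closed at C1–C2, and a separately made, stereodefined 1,2-dioxane aldehyde is attached by olefination.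

Key step: step 8

- **Labels.** Decalin atoms are C1–C8a, as in 1,4,4a,7,8,8a-hexahydronaphthalene. Side-chain atoms are S1 (carboxyl carbon), S2 (CHMe), S3 (CH–O), S4, S5, S6 (C(Me)–O), S7 and S8 (CH2 on C2).
- **Remark on the precursor.** The chain end is carried as a tert-butyldiphenylsilyl ether instead of a thioether. Sulfur would bind the ruthenium catalyst of step 7 and would be oxidised by peroxide reagents, whereas oxygen leads to the aldehyde that fixes the C2=C3 alkene in step 13. The carbinol centre comes from the chiral pool and not from an asymmetric addition to a dialkyl ketone.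
- **Stereochemical check.** (R) at the lactone carbinol carbon maps through the boat onto (1S,2R) in acid 14 and onto (4aR,8aS) in the target.
- **Assumption.** Step 11 may end by proton loss from C4, C2 or the C3 methyl group. Compounds 18–20 are drawn as the C3=C4 isomer with C2 unassigned, the isomers are not separated, and step 13 merges them all into 21.

**Fragment 1: rings A and B**

Step 1
Reactants: 1 (R)-(−)-linalool
Product: 3 (5R)-5-methyl-5-vinyltetrahydrofuran-2-ol (anomers), via secondary ozonide 2 (not isolated)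
Conditions: O3 (1 equiv), CH2Cl2, −78 °C; PPh3, −78 °C → rt
Reagents that add atoms: ozone, [O-][O+]=O
Why: Chemoselective ozonolysis should take the electron-rich trisubstituted alkene before the vinyl group next to the carbinol, and the freed 4-hydroxy aldehyde closes to the lactol without touching the stereocentre.

Step 2
Reactants: 3 (5R)-5-methyl-5-vinyltetrahydrofuran-2-ol
Product: 4 (3R)-7-methoxy-3-methylhepta-1,6-dien-3-ol (E/Z mixture)
Conditions: MeOCH2PPh3Cl, KOt-Bu, THF, 0 °C → rt
Reagents that add atoms: (methoxymethyl)triphenylphosphonium chloride, COC[P+](c1ccccc1)(c1ccccc1)c1ccccc1.[Cl-]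
Why: In this Wittig homologation the lactol reacts through its open hydroxy-aldehyde form, which adds the one carbon that a six-membered lactone needs and leaves the carbinol centre alone.

Step 3
Reactants: 4 (3R)-7-methoxy-3-methylhepta-1,6-dien-3-ol
Product: 5 (6R)-6-methyl-6-vinyltetrahydro-2H-pyran-2-ol (anomers)
Conditions: PPTS (cat.), THF–H2O, 40 °C
Reagents that add atoms: water, O
Why: Acid-catalysed enol ether hydrolysis gives an oxocarbenium ion that the tertiary hydroxyl traps in a six-membered ring, and the mild acid should spare the tertiary allylic C–O bond.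

Step 4
Reactants: 5 (6R)-6-methyl-6-vinyltetrahydro-2H-pyran-2-ol
Product: 6 (6R)-6-methyl-6-vinyltetrahydro-2H-pyran-2-one
Conditions: TEMPO (cat.), PhI(OAc)2, CH2Cl2, rt
Reagents that add atoms: none
Why: Oxoammonium (TEMPO) oxidation converts a lactol into the lactone and does not attack a monosubstituted alkene.

Step 5
Reactants: 7 pent-1-en-4-yne
Product: 9 (2E)-3-methylhexa-2,5-dien-1-ol, via alkenylalane 8 (not isolated)
Conditions: Me3Al, Cp2ZrCl2 (cat.), CH2Cl2, 0 °C → rt; n-BuLi, THF, −78 °C; (CH2O)n, → rt; aqueous work-up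
Reagents that add atoms: trimethylaluminium, C[Al](C)C; paraformaldehyde (as formaldehyde), C=O
Why: Zirconium-catalysed carboalumination adds Me–Al syn to the terminal alkyne much faster than to the alkene, which fixes the E trisubstituted alkene, and the derived alanate is hydroxymethylated with retention.

Step 6
Reactants: 9 (2E)-3-methylhexa-2,5-dien-1-ol
Product: 10 tert-butyl{[(2E)-3-methylhexa-2,5-dienyl]oxy}diphenylsilane
Conditions: TBDPSCl, imidazole, DMF, rt
Reagents that add atoms: tert-butyldiphenylsilyl chloride, CC(C)(C)[Si](Cl)(c1ccccc1)c1ccccc1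
Why: Standard O-silylation gives a bulky, weakly Lewis-basic ether that tolerates amide base, methyl organometallics and a cold Lewis acid.

Step 7
Reactants: 6 (6R)-6-methyl-6-vinyltetrahydro-2H-pyran-2-one; 10 tert-butyl{[(2E)-3-methylhexa-2,5-dienyl]oxy}diphenylsilane (2 equiv)
Product: 11 (6R)-6-[(1E,4E)-6-(tert-butyldiphenylsilyloxy)-4-methylhexa-1,4-dienyl]-6-methyltetrahydro-2H-pyran-2-one
Conditions: second-generation Hoveyda–Grubbs catalyst (5 mol %), 1,4-benzoquinone (10 mol %), CH2Cl2, 40 °C
Reagents that add atoms: none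
Why: Olefin cross-metathesis pairs an unhindered terminal alkene with a vinyl group on a fully substituted carbon that cannot homodimerise, so the bulky neighbour enforces the E alkene while the trisubstituted alkene stays a spectator and the quinone suppresses alkene migration.

Step 8
Reactants: 11 (6R)-6-[(1E,4E)-6-(tert-butyldiphenylsilyloxy)-4-methylhexa-1,4-dienyl]-6-methyltetrahydro-2H-pyran-2-one
Product: 14 (1S,2R)-2-[(2E)-4-(tert-butyldiphenylsilyloxy)-2-methylbut-2-enyl]-4-methylcyclohex-3-ene-1-carboxylic acid (cis), via silyl ketene acetal 12 (not isolated), via silyl ester 13 (not isolated)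
Conditions: LiN(i-Pr)2 (LDA), THF, −78 °C; TBSCl, DMPU, −78 °C → rt; toluene, 110 °C; AcOH–THF–H2O, rt
Reagents that add atoms: tert-butyldimethylsilyl chloride, CC(C)(C)[Si](C)(C)Cl (in 12 and 13 only; lost again on hydrolysis)
Why: Kinetic deprotonation and O-silylation turn the lactone into cyclic silyl ketene acetal 12, whose C3=C2–O1–C6–C1'=C2' array undergoes a concerted suprafacial [3,3] shift on heating, which is the Ireland–Claisen rearrangement in its known ring-contracting lactone variant. Ring A closes as a six-membered carbocycle by bond formation between lactone C3 (future C8a) and the alkene terminus C2' (future C4a) while C6–O1 breaks, so the old carbinol carbon becomes C6 of the new C5=C6 alkene. Because the two-carbon tether C4–C5 ties both ends of the array together, only a boat-shaped transition state resembling bicyclo[2.2.2]octane can be reached. In that boat the E substituent on C2' ends cis to the carboxyl group, which sets C4a relative to C8a. The absolute configuration of both centres comes from the (R) carbinol carbon, because its axial alkenyl group can reach only one face of the ketene acetal and so gives (1S,2R)-14. The step needs an E alkene and clean O-silylation, secured by the metathesis at the quaternary centre and by a hard silyl chloride in a dipolar cosolvent, and it is driven by loss of the tertiary allylic C–O bond and gain of the silyl ester.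

Step 9
Reactants: 14 (1S,2R)-acid
Product: 15 methyl (1S,2R)-2-[(2E)-4-(tert-butyldiphenylsilyloxy)-2-methylbut-2-enyl]-4-methylcyclohex-3-ene-1-carboxylate
Conditions: MeI, K2CO3, DMF, rt
Reagents that add atoms: iodomethane, CI
Why: SN2 O-alkylation of the carboxylate is too mild to epimerise C8a.

Step 10
Reactants: 15 methyl ester
Product: 17 2-{(1S,2R)-2-[(2E)-4-(tert-butyldiphenylsilyloxy)-2-methylbut-2-enyl]-4-methylcyclohex-3-enyl}propan-2-ol, via methyl ketone 16 (not isolated)
Conditions: MeMgBr (3 equiv), CeCl3, THF, −78 → 0 °C; aqueous work-up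
Reagents that add atoms: methylmagnesium bromide, C[Mg]Br
Why: Double 1,2-addition of a weakly basic organocerium-type methyl reagent to the ester should outrun enolisation of ketone 16, so the cis relationship is kept and C1 receives both methyl groups.

Step 11
Reactants: 17 tertiary carbinol
Product: 18 tert-butyl{[(4aS,8aS)-1,1,3,6-tetramethyl-1,2,4a,7,8,8a-hexahydronaphthalen-2-yl]methoxy}diphenylsilane (cis-fused; C2 unassigned)
Conditions: SnCl4 (1.5 equiv), 2,6-di-tert-butyl-4-methylpyridine (2 equiv), CH2Cl2, −78 °C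
Reagents that add atoms: none
Why: In this cation–olefin cyclisation SnCl4 ionises the tertiary carbinol, the trisubstituted alkene captures C1 at its CH terminus C2 (6-endo, Markovnikov), and the hindered pyridine takes up the released proton, so the C5=C6 alkene and both ring-fusion centres should stay untouched.

Step 12
Reactants: 18 bicyclic silyl ether
Product: 19 [(4aS,8aS)-1,1,3,6-tetramethyl-1,2,4a,7,8,8a-hexahydronaphthalen-2-yl]methanol (C2 unassigned)
Conditions: Bu4NF, THF, rt
Reagents that add atoms: none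
Why: Fluoride-induced desilylation frees the primary alcohol and affects nothing else in a hydrocarbon framework.

Step 13
Reactants: 19 bicyclic alcohol
Product: 21 (4aR,8aS)-1,1,3,6-tetramethyl-1,4,4a,7,8,8a-hexahydronaphthalene-2-carbaldehyde, via unconjugated aldehyde 20 (not isolated)
Conditions: Dess–Martin periodinane, CH2Cl2, rt; crude aldehyde, DBU, CH2Cl2, rt
Reagents that add atoms: none
Why: Dess–Martin oxidation followed by base-mediated conjugation (deprotonation at C2, reprotonation of the dienolate at its γ carbon) leads to the tetrasubstituted enal, which is the thermodynamic sink for every alkene regioisomer of step 11 and erases the C2 centre without acid.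

Step 14
Reactants: 21 enal
Product: 22 [(4aR,8aS)-1,1,3,6-tetramethyl-1,4,4a,7,8,8a-hexahydronaphthalen-2-yl]methanol
Conditions: NaBH4, CeCl3·7H2O, MeOH, 0 °C
Reagents that add atoms: none
Why: Luche reduction delivers hydride 1,2 to the hindered enal and leaves the C2=C3 alkene in place.

Step 15
Reactants: 22 allylic alcohol
Product: 23 {[(4aR,8aS)-1,1,3,6-tetramethyl-1,4,4a,7,8,8a-hexahydronaphthalen-2-yl]methyl}triphenylphosphonium bromide
Conditions: Ph3P·HBr, MeOH, rt
Reagents that add atoms: triphenylphosphine hydrobromide, Br.c1ccc(cc1)P(c1ccccc1)c1ccccc1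
Why: In this SN1-type phosphonium salt formation the mildly acidic salt ionises the allylic alcohol and the phosphine takes the unhindered primary terminus S8, as is usual for cyclogeranyl-type alcohols.

**Fragment 2: the dioxane aldehyde**

Step 16
Reactants: 24 geranyl acetate
Product: 26 (2E)-3-methyl-6-oxohex-2-enyl acetate, via secondary ozonide 25 (not isolated)
Conditions: O3 (1 equiv), CH2Cl2, −78 °C; PPh3, −78 °C → rt
Reagents that add atoms: ozone, [O-][O+]=O
Why: Chemoselective ozonolysis should cleave the remote isopropylidene group first, because the allylic acetate deactivates the 2,3-alkene.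

Step 17
Reactants: 27 (4R)-4-benzyl-3-propanoyl-1,3-oxazolidin-2-one; 26 (2E)-3-methyl-6-oxohex-2-enyl acetate
Product: 29 (2E,6S,7R)-8-[(4R)-4-benzyl-2-oxo-1,3-oxazolidin-3-yl]-6-hydroxy-3,7-dimethyl-8-oxooct-2-enyl acetate (syn aldol), via boron enolate 28 (not isolated)
Conditions: Bu2BOTf, Et3N, CH2Cl2, −78 → 0 °C; 26, −78 → 0 °C; pH 7 buffer, MeOH, H2O2
Reagents that add atoms: dibutylboron triflate, CCCCB(CCCC)OS(=O)(=O)C(F)(F)F (in 28 only)
Why: In the Evans syn aldol the Z boron enolate reacts through a chair transition state on the face left open by the benzyl group, which sets S2 in its final configuration and the S3 carbinol in the configuration that the later inversion requires.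

Step 18
Reactants: 29 aldol adduct
Product: 30 (2E,6S,7S)-6,8-dihydroxy-3,7-dimethyloct-2-enyl acetate
Conditions: NaBH4, THF–H2O, 0 °C → rt
Reagents that add atoms: none
Why: Reductive auxiliary removal works because hydride attacks the activated imide carbonyl, whereas NaBH4 does not reduce the acetate and no stereocentre is touched.

Step 19
Reactants: 30 diol
Product: 31 (2E,6S,7S)-8-(tert-butyldiphenylsilyloxy)-6-hydroxy-3,7-dimethyloct-2-enyl acetate
Conditions: TBDPSCl (1.05 equiv), imidazole, CH2Cl2, 0 °C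
Reagents that add atoms: tert-butyldiphenylsilyl chloride, CC(C)(C)[Si](Cl)(c1ccccc1)c1ccccc1
Why: Under steric control the bulky chloride silylates only the primary hydroxyl, and holding S1 at the alcohol level removes the acidic α-hydrogen that would trigger β-elimination in step 24.

Step 20
Reactants: 31 secondary alcohol
Product: 32 (2E,6S,7S)-1-acetoxy-8-(tert-butyldiphenylsilyloxy)-3,7-dimethyloct-2-en-6-yl methanesulfonate
Conditions: MsCl, Et3N, CH2Cl2, 0 °C
Reagents that add atoms: methanesulfonyl chloride, CS(=O)(=O)Cl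
Why: Sulfonylation turns S3–OH into a leaving group with retention and also blocks it from attacking the later epoxide.

Step 21
Reactants: 32 acetate mesylate
Product: 33 (2E,6S,7S)-8-(tert-butyldiphenylsilyloxy)-1-hydroxy-3,7-dimethyloct-2-en-6-yl methanesulfonate
Conditions: K2CO3 (cat.), MeOH, 0 °C
Reagents that add atoms: none
Why: Base-catalysed transesterification removes the acetate under conditions that leave a secondary mesylate and the silyl ether intact.

Step 22
Reactants: 33 allylic alcohol
Product: 34 (3S,4S)-5-(tert-butyldiphenylsilyloxy)-1-[(2R,3R)-3-(hydroxymethyl)-2-methyloxiran-2-yl]-4-methylpentan-3-yl methanesulfonate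
Conditions: Ti(Oi-Pr)4 (cat.), D-(−)-diethyl tartrate (cat.), t-BuOOH, 4 Å molecular sieves, CH2Cl2, −20 °C
Reagents that add atoms: tert-butyl hydroperoxide, CC(C)(C)OO
Why: In the Sharpless asymmetric epoxidation the D-(−)-tartrate catalyst delivers oxygen to one face of the E geraniol-type allylic alcohol, which gives the (2R,3R)-epoxide under reagent control and places the C–O bond at S6 on the side opposite to the final peroxide.

Step 23
Reactants: 34 epoxy alcohol
Product: 35 (2R,3S,6S,7S)-8-(tert-butyldiphenylsilyloxy)-3-hydroperoxy-1,2-dihydroxy-3,7-dimethyloctan-6-yl methanesulfonate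
Conditions: anhydrous H2O2 in Et2O (excess), H3PMo12O40 (cat.), rt
Reagents that add atoms: hydrogen peroxide, OO
Why: In this acid-catalysed perhydrolysis of an epoxide H2O2 attacks the activated oxirane at its tertiary carbon from the rear (borderline SN2), so S6 is set by inversion of the epoxide centre.

Step 24
Reactants: 35 hydroperoxy mesylate
Product: 36 (1R)-1-[(3S,6R)-6-{(2S)-1-(tert-butyldiphenylsilyloxy)propan-2-yl}-3-methyl-1,2-dioxan-3-yl]ethane-1,2-diol
Conditions: KOt-Bu (1.0 equiv), 18-crown-6, THF, 0 °C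
Reagents that add atoms: none
Why: In this intramolecular SN2 alkylation of a hydroperoxide (6-exo-tet) one equivalent of base deprotonates only the far more acidic OOH, and the peroxide anion displaces the mesylate with inversion, which sets S3 and closes the dioxane.

Step 25
Reactants: 36 dioxane diol
Product: 37 (3S,6R)-6-[(2S)-1-(tert-butyldiphenylsilyloxy)propan-2-yl]-3-methyl-1,2-dioxane-3-carbaldehyde
Conditions: NaIO4, THF–H2O, 0 °C
Reagents that add atoms: none
Why: Periodate glycol cleavage removes the hydroxymethyl carbon and the leftover carbinol stereocentre, leaves the dialkyl peroxide intact and gives a non-enolisable aldehyde at S7.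

**Union and finish**

Step 26
Reactants: 23 phosphonium bromide; 37 dioxane aldehyde
Product: 39 tert-butyl{(2S)-2-[(3R,6S)-6-methyl-6-{(E)-2-[(4aR,8aS)-1,1,3,6-tetramethyl-1,4,4a,7,8,8a-hexahydronaphthalen-2-yl]ethenyl}-1,2-dioxan-3-yl]propoxy}diphenylsilane (alkene geometry of no consequence), via phosphorus ylide 38 (not isolated)
Conditions: NaN(SiMe3)2, THF, −78 → 0 °C; 37, −78 °C → rt
Reagents that add atoms: none
Why: In the Wittig olefination the allylic ylide adds to the aldehyde carbonyl faster than to the hindered O–O bond and forges S8=S7, and the quaternary S6 cannot epimerise.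

Step 27
Reactants: 39 diene
Product: 40 tert-butyl{(2S)-2-[(3R,6R)-6-methyl-6-{2-[(4aR,8aS)-1,1,3,6-tetramethyl-1,4,4a,7,8,8a-hexahydronaphthalen-2-yl]ethyl}-1,2-dioxan-3-yl]propoxy}diphenylsilane
Conditions: KO2CN=NCO2K, AcOH, MeOH–CH2Cl2, 0 °C → rt, added in portions until 39 is consumed
Reagents that add atoms: none
Why: Diimide reduction transfers H2 in a concerted syn fashion, does not cleave O–O bonds and slows steeply with alkene substitution, so the only disubstituted alkene should be reduced before the tri- and tetrasubstituted ring alkenes.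

Step 28
Reactants: 40 silyl ether
Product: 41 (2S)-2-[(3R,6R)-6-methyl-6-{2-[(4aR,8aS)-1,1,3,6-tetramethyl-1,4,4a,7,8,8a-hexahydronaphthalen-2-yl]ethyl}-1,2-dioxan-3-yl]propan-1-ol
Conditions: Bu4NF, AcOH, THF, 0 °C → rt
Reagents that add atoms: none
Why: Fluoride desilylation buffered with acetic acid frees S1–OH without exposing the S3–H of the peroxide to base.

Step 29
Reactants: 41 primary alcohol
Product: 43 (2R)-2-[(3R,6R)-6-methyl-6-{2-[(4aR,8aS)-1,1,3,6-tetramethyl-1,4,4a,7,8,8a-hexahydronaphthalen-2-yl]ethyl}-1,2-dioxan-3-yl]propanoic acid, via aldehyde 42 (not isolated)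
Conditions: TEMPO (cat.), PhI(OAc)2 (2.2 equiv), MeCN–H2O (pH 7), rt
Reagents that add atoms: water, O
Why: TEMPO/PhI(OAc)2 oxidation runs through the aldehyde hydrate at near-neutral pH, so neither epimerisation at S2, β-elimination of the peroxide nor attack on the ring alkenes is expected.

**Compound list**

1 | (R)-(−)-linalool, (3R)-3,7-dimethylocta-1,6-dien-3-ol | C[C@](O)(C=C)CCC=C(C)C | starting material
2 | (3R)-5-(5,5-dimethyl-1,2,4-trioxolan-3-yl)-3-methylpent-1-en-3-ol (secondary ozonide) | C[C@](O)(C=C)CCC1OOC(C)(C)O1 | intermediate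
3 | (5R)-5-methyl-5-vinyltetrahydrofuran-2-ol (anomers) | C[C@]1(C=C)CCC(O)O1 | intermediate
4 | (3R)-7-methoxy-3-methylhepta-1,6-dien-3-ol (E/Z) | C[C@](O)(C=C)CCC=COC | intermediate
5 | (6R)-6-methyl-6-vinyltetrahydro-2H-pyran-2-ol (anomers) | C[C@]1(C=C)CCCC(O)O1 | intermediate
6 | (6R)-6-methyl-6-vinyltetrahydro-2H-pyran-2-one | C[C@]1(C=C)CCCC(=O)O1 | intermediate
7 | pent-1-en-4-yne | C=CCC#C | starting material
8 | dimethyl[(1E)-2-methylpenta-1,4-dienyl]alane | C=CC/C(C)=C/[Al](C)C | intermediate
9 | (2E)-3-methylhexa-2,5-dien-1-ol | C=CC/C(C)=C/CO | intermediate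
10 | tert-butyl{[(2E)-3-methylhexa-2,5-dienyl]oxy}diphenylsilane | C=CC/C(C)=C/CO[Si](c1ccccc1)(c1ccccc1)C(C)(C)C | intermediate
11 | (6R)-6-[(1E,4E)-6-(tert-butyldiphenylsilyloxy)-4-methylhexa-1,4-dienyl]-6-methyltetrahydro-2H-pyran-2-one | C[C@]1(/C=C/C/C(C)=C/CO[Si](c2ccccc2)(c2ccccc2)C(C)(C)C)CCCC(=O)O1 | intermediate
12 | (2R)-6-(tert-butyldimethylsilyloxy)-2-[(1E,4E)-6-(tert-butyldiphenylsilyloxy)-4-methylhexa-1,4-dienyl]-2-methyl-3,4-dihydro-2H-pyran | C[C@]1(/C=C/C/C(C)=C/CO[Si](c2ccccc2)(c2ccccc2)C(C)(C)C)CCC=C(O[Si](C)(C)C(C)(C)C)O1 | intermediate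
13 | tert-butyldimethylsilyl ester of 14 | CC1=C[C@@H](C/C(C)=C/CO[Si](c2ccccc2)(c2ccccc2)C(C)(C)C)[C@@H](C(=O)O[Si](C)(C)C(C)(C)C)CC1 | intermediate
14 | (1S,2R)-2-[(2E)-4-(tert-butyldiphenylsilyloxy)-2-methylbut-2-enyl]-4-methylcyclohex-3-ene-1-carboxylic acid | CC1=C[C@@H](C/C(C)=C/CO[Si](c2ccccc2)(c2ccccc2)C(C)(C)C)[C@@H](C(=O)O)CC1 | intermediate
15 | methyl ester of 14 | CC1=C[C@@H](C/C(C)=C/CO[Si](c2ccccc2)(c2ccccc2)C(C)(C)C)[C@@H](C(=O)OC)CC1 | intermediate
16 | 1-{(1S,2R)-2-[(2E)-4-(tert-butyldiphenylsilyloxy)-2-methylbut-2-enyl]-4-methylcyclohex-3-enyl}ethanone | CC1=C[C@@H](C/C(C)=C/CO[Si](c2ccccc2)(c2ccccc2)C(C)(C)C)[C@@H](C(C)=O)CC1 | intermediate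
17 | 2-{(1S,2R)-2-[(2E)-4-(tert-butyldiphenylsilyloxy)-2-methylbut-2-enyl]-4-methylcyclohex-3-enyl}propan-2-ol | CC1=C[C@@H](C/C(C)=C/CO[Si](c2ccccc2)(c2ccccc2)C(C)(C)C)[C@@H](C(C)(C)O)CC1 | intermediate
18 | tert-butyl{[(4aS,8aS)-1,1,3,6-tetramethyl-1,2,4a,7,8,8a-hexahydronaphthalen-2-yl]methoxy}diphenylsilane (C2 unassigned) | CC1=C[C@H]2C=C(C)C(CO[Si](c3ccccc3)(c3ccccc3)C(C)(C)C)C(C)(C)[C@H]2CC1 | intermediate
19 | [(4aS,8aS)-1,1,3,6-tetramethyl-1,2,4a,7,8,8a-hexahydronaphthalen-2-yl]methanol (C2 unassigned) | CC1=C[C@H]2C=C(C)C(CO)C(C)(C)[C@H]2CC1 | intermediate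
20 | (4aS,8aS)-1,1,3,6-tetramethyl-1,2,4a,7,8,8a-hexahydronaphthalene-2-carbaldehyde (C2 unassigned) | CC1=C[C@H]2C=C(C)C(C=O)C(C)(C)[C@H]2CC1 | intermediate
21 | (4aR,8aS)-1,1,3,6-tetramethyl-1,4,4a,7,8,8a-hexahydronaphthalene-2-carbaldehyde | CC1=C[C@H]2CC(C)=C(C=O)C(C)(C)[C@H]2CC1 | intermediate
22 | [(4aR,8aS)-1,1,3,6-tetramethyl-1,4,4a,7,8,8a-hexahydronaphthalen-2-yl]methanol | CC1=C[C@H]2CC(C)=C(CO)C(C)(C)[C@H]2CC1 | intermediate
23 | {[(4aR,8aS)-1,1,3,6-tetramethyl-1,4,4a,7,8,8a-hexahydronaphthalen-2-yl]methyl}triphenylphosphonium bromide | CC1=C[C@H]2CC(C)=C(C[P+](c3ccccc3)(c3ccccc3)c3ccccc3)C(C)(C)[C@H]2CC1.[Br-] | intermediate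
24 | geranyl acetate | CC(C)=CCC/C(C)=C/COC(C)=O | starting material
25 | (2E)-5-(5,5-dimethyl-1,2,4-trioxolan-3-yl)-3-methylpent-2-enyl acetate (secondary ozonide) | CC(=O)OC/C=C(\C)CCC1OOC(C)(C)O1 | intermediate
26 | (2E)-3-methyl-6-oxohex-2-enyl acetate | CC(=O)OC/C=C(\C)CCC=O | intermediate
27 | (4R)-4-benzyl-3-propanoyl-1,3-oxazolidin-2-one | CCC(=O)N1[C@H](Cc2ccccc2)COC1=O | starting material
28 | (Z)-dibutylboron enolate of 27 | C/C=C(\OB(CCCC)CCCC)N1[C@H](Cc2ccccc2)COC1=O | intermediate
29 | (2E,6S,7R)-8-[(4R)-4-benzyl-2-oxo-1,3-oxazolidin-3-yl]-6-hydroxy-3,7-dimethyl-8-oxooct-2-enyl acetate | CC(=O)OC/C=C(\C)CC[C@H](O)[C@@H](C)C(=O)N1[C@H](Cc2ccccc2)COC1=O | intermediate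
30 | (2E,6S,7S)-6,8-dihydroxy-3,7-dimethyloct-2-enyl acetate | CC(=O)OC/C=C(\C)CC[C@H](O)[C@@H](C)CO | intermediate
31 | (2E,6S,7S)-8-(tert-butyldiphenylsilyloxy)-6-hydroxy-3,7-dimethyloct-2-enyl acetate | CC(=O)OC/C=C(\C)CC[C@H](O)[C@@H](C)CO[Si](c1ccccc1)(c1ccccc1)C(C)(C)C | intermediate
32 | (2E,6S,7S)-1-acetoxy-8-(tert-butyldiphenylsilyloxy)-3,7-dimethyloct-2-en-6-yl methanesulfonate | CC(=O)OC/C=C(\C)CC[C@H](OS(C)(=O)=O)[C@@H](C)CO[Si](c1ccccc1)(c1ccccc1)C(C)(C)C | intermediate
33 | (2E,6S,7S)-8-(tert-butyldiphenylsilyloxy)-1-hydroxy-3,7-dimethyloct-2-en-6-yl methanesulfonate | OC/C=C(\C)CC[C@H](OS(C)(=O)=O)[C@@H](C)CO[Si](c1ccccc1)(c1ccccc1)C(C)(C)C | intermediate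
34 | (3S,4S)-5-(tert-butyldiphenylsilyloxy)-1-[(2R,3R)-3-(hydroxymethyl)-2-methyloxiran-2-yl]-4-methylpentan-3-yl methanesulfonate | OC[C@H]1O[C@]1(C)CC[C@H](OS(C)(=O)=O)[C@@H](C)CO[Si](c2ccccc2)(c2ccccc2)C(C)(C)C | intermediate
35 | (2R,3S,6S,7S)-8-(tert-butyldiphenylsilyloxy)-3-hydroperoxy-1,2-dihydroxy-3,7-dimethyloctan-6-yl methanesulfonate | OC[C@@H](O)[C@@](C)(OO)CC[C@H](OS(C)(=O)=O)[C@@H](C)CO[Si](c1ccccc1)(c1ccccc1)C(C)(C)C | intermediate
36 | (1R)-1-[(3S,6R)-6-{(2S)-1-(tert-butyldiphenylsilyloxy)propan-2-yl}-3-methyl-1,2-dioxan-3-yl]ethane-1,2-diol | OC[C@@H](O)[C@]1(C)CC[C@H]([C@@H](C)CO[Si](c2ccccc2)(c2ccccc2)C(C)(C)C)OO1 | intermediate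
37 | (3S,6R)-6-[(2S)-1-(tert-butyldiphenylsilyloxy)propan-2-yl]-3-methyl-1,2-dioxane-3-carbaldehyde | O=C[C@]1(C)CC[C@H]([C@@H](C)CO[Si](c2ccccc2)(c2ccccc2)C(C)(C)C)OO1 | intermediate
38 | {[(4aR,8aS)-1,1,3,6-tetramethyl-1,4,4a,7,8,8a-hexahydronaphthalen-2-yl]methylidene}triphenylphosphorane | CC1=C[C@H]2CC(C)=C(C=P(c3ccccc3)(c3ccccc3)c3ccccc3)C(C)(C)[C@H]2CC1 | intermediate
39 | S7=S8 alkene, silyl ether (drawn E) | CC1=C[C@H]2CC(C)=C(/C=C/[C@]3(C)CC[C@H]([C@@H](C)CO[Si](c4ccccc4)(c4ccccc4)C(C)(C)C)OO3)C(C)(C)[C@H]2CC1 | intermediate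
40 | saturated silyl ether, (2S,3R,6R) side chain, (4aR,8aS) decalin | CC1=C[C@H]2CC(C)=C(CC[C@]3(C)CC[C@H]([C@@H](C)CO[Si](c4ccccc4)(c4ccccc4)C(C)(C)C)OO3)C(C)(C)[C@H]2CC1 | intermediate
41 | (2S)-2-[(3R,6R)-6-methyl-6-{2-[(4aR,8aS)-1,1,3,6-tetramethyl-1,4,4a,7,8,8a-hexahydronaphthalen-2-yl]ethyl}-1,2-dioxan-3-yl]propan-1-ol | CC1=C[C@H]2CC(C)=C(CC[C@]3(C)CC[C@H]([C@@H](C)CO)OO3)C(C)(C)[C@H]2CC1 | intermediate
42 | (2R)-2-[(3R,6R)-…-1,2-dioxan-3-yl]propanal (aldehyde of 41) | CC1=C[C@H]2CC(C)=C(CC[C@]3(C)CC[C@H]([C@@H](C)C=O)OO3)C(C)(C)[C@H]2CC1 | intermediate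
43 | (2R)-2-[(3R,6R)-6-methyl-6-{2-[(4aR,8aS)-1,1,3,6-tetramethyl-1,4,4a,7,8,8a-hexahydronaphthalen-2-yl]ethyl}-1,2-dioxan-3-yl]propanoic acid | CC1=C[C@H]2CC(C)=C(CC[C@]3(C)CC[C@H]([C@@H](C)C(=O)O)OO3)C(C)(C)[C@H]2CC1 | target

Total step count: 29. Longest linear sequence: 17 steps (steps 1–4, 7–15, 26–29).

**Steps most likely to fail**

**Step 11 (ring B closure).**
- What may go wrong: hydride migration from C8a to the cationic C1, proton loss to an isopropenyl or isopropylidene group, or ionisation of the allylic silyl ether may outrun ring closure. Any of these costs material or erodes the cis ring fusion.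
- Fallback (from 17, back at 21): the simple alkene is replaced by a far more nucleophilic, silyl-terminated partner.
  - Bu4NF would free the diol 2-{(1S,2R)-2-[(2E)-4-hydroxy-2-methylbut-2-enyl]-4-methylcyclohex-3-enyl}propan-2-ol F4.
  - MnO2 would oxidise only its allylic alcohol to the hydroxy enal F5.
  - TMSOTf/Et3N would convert F5 into the bis(trimethylsilyl) compound F6, a silyl dienol ether that also carries a tertiary silyl ether.
  - Catalytic TMSOTf at −78 °C would ionise the tertiary silyl ether, and the dienol ether would capture C1 at its α carbon C2 (Lewis-acid-induced tert-alkylation of a silyl enol ether). No proton is released, and the product is the exo-methylene aldehyde F7.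
  - DBU conjugates F7 to 21.

**Step 8 (key step).**
- What may go wrong: the ketene acetal may hydrolyse or suffer C-silylation, or the tertiary allylic C–O bond may ionise on heating, so that material is lost by elimination before the strained boat is reached.
- Fallback (from 10, back at 14): ring A is made by cycloaddition instead.
  - Cross-metathesis of 10 with methyl vinyl ketone would give the dienone (3E,6E)-8-(tert-butyldiphenylsilyloxy)-6-methylocta-3,6-dien-2-one F1.
  - Wittig methylenation (Ph3P=CH2) would give the triene tert-butyl{[(2E,5E)-3,7-dimethylocta-2,5,7-trienyl]oxy}diphenylsilane F2.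
  - An Et2AlCl-promoted endo Diels–Alder reaction with (R)-3-acryloyl-4-benzyl-1,3-oxazolidin-2-one would give the cis imide F3. Both diene substituents direct to the same regioisomer, and the benzyl group shields one face.
  - LiOH/H2O2 cleaves F3 to 14.

**Step 23 (perhydrolysis).**
- What may go wrong: the opening may drift toward an open carbocation with loss of configuration at S6, or molybdenum peroxo species may cleave the β-hydroxy hydroperoxide.
- Fallback (from 34, back at 36): the order of the two C–O bond formations is swapped, so that the tertiary centre is attacked intramolecularly.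
  - The preformed caesium salt of 2-methoxyprop-2-yl hydroperoxide (from CsOH) in DMF would displace the mesylate with inversion and give the peroxyketal F8.
  - Catalytic camphorsulfonic acid in wet CH2Cl2 would unmask the secondary hydroperoxide F9.
  - Under the same acid F9 opens the epoxide at its tertiary carbon in the 6-exo mode with inversion and gives 36.

**Further compounds**

F1 | step 8 | (3E,6E)-8-(tert-butyldiphenylsilyloxy)-6-methylocta-3,6-dien-2-one | CC(=O)/C=C/C/C(C)=C/CO[Si](c1ccccc1)(c1ccccc1)C(C)(C)C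
F2 | step 8 | tert-butyl{[(2E,5E)-3,7-dimethylocta-2,5,7-trienyl]oxy}diphenylsilane | C=C(C)/C=C/C/C(C)=C/CO[Si](c1ccccc1)(c1ccccc1)C(C)(C)C
F3 | step 8 | (4R)-4-benzyl-3-{(1S,2R)-2-[(2E)-4-(tert-butyldiphenylsilyloxy)-2-methylbut-2-enyl]-4-methylcyclohex-3-ene-1-carbonyl}-1,3-oxazolidin-2-one | CC1=C[C@@H](C/C(C)=C/CO[Si](c2ccccc2)(c2ccccc2)C(C)(C)C)[C@@H](C(=O)N2[C@H](Cc3ccccc3)COC2=O)CC1
F4 | step 11 | 2-{(1S,2R)-2-[(2E)-4-hydroxy-2-methylbut-2-enyl]-4-methylcyclohex-3-enyl}propan-2-ol | CC1=C[C@@H](C/C(C)=C/CO)[C@@H](C(C)(C)O)CC1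
F5 | step 11 | (2E)-4-[(1R,6S)-6-(2-hydroxypropan-2-yl)-3-methylcyclohex-2-enyl]-3-methylbut-2-enal | CC1=C[C@@H](C/C(C)=C/C=O)[C@@H](C(C)(C)O)CC1
F6 | step 11 | bis(trimethylsilyl) derivative of F5 (1-silyloxy-3-methylene-1-butenyl dienol ether, tertiary silyl ether) | CC1=C[C@@H](CC(=C)/C=C/O[Si](C)(C)C)[C@@H](C(C)(C)O[Si](C)(C)C)CC1
F7 | step 11 | cis-fused 1,1,6-trimethyl-3-methylene-1,2,3,4,4a,7,8,8a-octahydronaphthalene-2-carbaldehyde (ring-fusion centres as in 21, C2 unassigned) | CC1=C[C@H]2CC(=C)C(C=O)C(C)(C)[C@H]2CC1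
F8 | step 23 | S3-(2-methoxyprop-2-yl)peroxy epoxy alcohol (S3 inverted relative to 34) | OC[C@H]1O[C@]1(C)CC[C@@H](OOC(C)(C)OC)[C@@H](C)CO[Si](c2ccccc2)(c2ccccc2)C(C)(C)C
F9 | step 23 | S3-hydroperoxy epoxy alcohol | OC[C@H]1O[C@]1(C)CC[C@@H](OO)[C@@H](C)CO[Si](c2ccccc2)(c2ccccc2)C(C)(C)C
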